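**Retrosynthetic overview**
- Target ⇐ fluoride removal of all four silicon groups from the silylated enone ⇐ oxidation of an allylic alcohol ⇐ 1,2-addition of an (E)-alkenylzinc (from TMS-protected 2-methylbut-3-yn-2-ol) to an (S)-α-methyl aldehyde.
- Key disconnection, Cα–CH2: the (S)-aldehyde ⇐ propanal + an ortho-silyloxy vinylarene by enantioselective photoredox/enamine/thiol hydrogen-atom-transfer anti-Markovnikov hydroalkylation, which makes the bond and the only stereocentre in one operation.
- Enabling feature: the CH2 to be bonded is the homobenzylic carbon of the ArCH2–CH2 link on the benzene ring, i.e. the terminal carbon of a latent aryl–CH=CH2 whose benzylic carbon holds the ring-stabilised radical after addition; its partner is the α-CH(CH3) of a carbonyl, i.e. C2 of the propanal enamine.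
- Vinylarene ⇐ Stille vinylation of an aryl bromide; the (E)-4-hydroxy-3-methylbut-2-enyl arm ⇐ aromatic Claisen allylation, cross-metathesis with methacrolein and Luche reduction, all from 3-bromo-4-hydroxybenzoic acid.
- Rings: the benzene ring is bought; no ring is formed in the route.

Key step: step 9

Assumption: the facial sense of the imidazolidinone in the key step is taken from the accepted shielding model for enamine radical cations; should it prove opposite, the antipodal catalyst would be used.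

**Step 1**
Reactants: 1 3-bromo-4-hydroxybenzoic acid
Product: 2 2-(trimethylsilyl)ethyl 3-bromo-4-hydroxybenzoate
Conditions: Me3SiCH2CH2OH (1.1 equiv), PPh3, DIAD, THF, 0 °C to rt
Reagents that add atoms: 2-(trimethylsilyl)ethanol, C[Si](C)(C)CCO
Why: Mitsunobu esterification, in which the carboxylic acid is by far the more acidic pronucleophile and should be alkylated in preference to the phenol, giving an ester that fluoride can remove at the end.

**Step 2**
Reactants: 2 2-(trimethylsilyl)ethyl 3-bromo-4-hydroxybenzoate; 3 allyl bromide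
Product: 4 2-(trimethylsilyl)ethyl 4-(allyloxy)-3-bromobenzoate
Conditions: K2CO3, DMF, rt
Reagents that add atoms: none
Why: Williamson O-allylation of the acidic phenol under mild carbonate conditions that leave the ester untouched.

**Step 3**
Reactants: 4 2-(trimethylsilyl)ethyl 4-(allyloxy)-3-bromobenzoate
Product: 5 2-(trimethylsilyl)ethyl 3-allyl-5-bromo-4-hydroxybenzoate
Conditions: N,N-diethylaniline, 185 °C, sealed tube
Reagents that add atoms: none
Why: aromatic Claisen rearrangement ([3,3] shift, then tautomerisation) should deliver the allyl group to the only unsubstituted ortho position.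

**Step 4**
Reactants: 5 2-(trimethylsilyl)ethyl 3-allyl-5-bromo-4-hydroxybenzoate
Product: 6 2-(trimethylsilyl)ethyl 3-allyl-5-bromo-4-[(tert-butyldimethylsilyl)oxy]benzoate
Conditions: TBSCl, imidazole, DMF, 40 °C
Reagents that add atoms: tert-butyldimethylsilyl chloride, CC(C)(C)[Si](C)(C)Cl
Why: silyl ether formation masks the phenol so that it cannot add to the enal of steps 5 and 6 (oxa-Michael) or quench later organometallic reagents.

**Step 5**
Reactants: 6 2-(trimethylsilyl)ethyl 3-allyl-5-bromo-4-[(tert-butyldimethylsilyl)oxy]benzoate; 7 methacrolein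
Product: 8 2-(trimethylsilyl)ethyl 3-bromo-4-[(tert-butyldimethylsilyl)oxy]-5-[(2E)-3-methyl-4-oxobut-2-en-1-yl]benzoate
Conditions: 7 (10 equiv), second-generation Grubbs catalyst (H2IMes)(PCy3)Cl2Ru=CHPh (5 mol%), CH2Cl2, 40 °C
Reagents that add atoms: none
Why: olefin cross-metathesis of a terminal olefin with a 1,1-disubstituted enal, where thermodynamic control should place the formyl group trans to the chain and so fix the E trisubstituted olefin.

**Step 6**
Reactants: 8 2-(trimethylsilyl)ethyl 3-bromo-4-[(tert-butyldimethylsilyl)oxy]-5-[(2E)-3-methyl-4-oxobut-2-en-1-yl]benzoate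
Product: 9 2-(trimethylsilyl)ethyl 3-bromo-4-[(tert-butyldimethylsilyl)oxy]-5-[(2E)-4-hydroxy-3-methylbut-2-en-1-yl]benzoate
Conditions: NaBH4, CeCl3·7H2O, MeOH, 0 °C
Reagents that add atoms: none
Why: Luche reduction should give clean 1,2-reduction of the enal with retention of olefin geometry, while the benzoate ester and the aryl bromide are inert.

**Step 7**
Reactants: 9 2-(trimethylsilyl)ethyl 3-bromo-4-[(tert-butyldimethylsilyl)oxy]-5-[(2E)-4-hydroxy-3-methylbut-2-en-1-yl]benzoate
Product: 10 2-(trimethylsilyl)ethyl 3-bromo-4-[(tert-butyldimethylsilyl)oxy]-5-[(2E)-4-[(tert-butyldimethylsilyl)oxy]-3-methylbut-2-en-1-yl]benzoate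
Conditions: TBSCl, imidazole, DMF, rt
Reagents that add atoms: tert-butyldimethylsilyl chloride, CC(C)(C)[Si](C)(C)Cl
Why: silylation of the primary allylic alcohol keeps it out of the later oxidation and lets all protecting groups leave together with fluoride.

**Step 8**
Reactants: 10 2-(trimethylsilyl)ethyl 3-bromo-4-[(tert-butyldimethylsilyl)oxy]-5-[(2E)-4-[(tert-butyldimethylsilyl)oxy]-3-methylbut-2-en-1-yl]benzoate; 11 tributyl(vinyl)stannane
Product: 12 2-(trimethylsilyl)ethyl 4-[(tert-butyldimethylsilyl)oxy]-3-[(2E)-4-[(tert-butyldimethylsilyl)oxy]-3-methylbut-2-en-1-yl]-5-vinylbenzoate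
Conditions: Pd(PPh3)4 (5 mol%), toluene, 100 °C
Reagents that add atoms: none
Why: Stille coupling (oxidative addition of zerovalent palladium into the aryl C–Br bond, vinyl transfer from tin, reductive elimination) runs without base and should spare the base-labile aryl silyl ether and the ester.

**Step 9**
Reactants: 12 2-(trimethylsilyl)ethyl 4-[(tert-butyldimethylsilyl)oxy]-3-[(2E)-4-[(tert-butyldimethylsilyl)oxy]-3-methylbut-2-en-1-yl]-5-vinylbenzoate; 13 propanal
Product: 14 2-(trimethylsilyl)ethyl 4-[(tert-butyldimethylsilyl)oxy]-3-[(2E)-4-[(tert-butyldimethylsilyl)oxy]-3-methylbut-2-en-1-yl]-5-[(3S)-3-methyl-4-oxobutyl]benzoate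
Conditions: 13 (5 equiv), Ir(Fmppy)2(dtbbpy)PF6 (1 mol%), (2R,5R)-5-benzyl-2-tert-butyl-3-methylimidazolidin-4-one·CF3CO2H (20 mol%), 2,4,6-(i-Pr)3C6H2SH (10 mol%), DME, blue LEDs, −40 °C
Reagents that add atoms: none
Why: The amine condenses with propanal to an E-enamine that the photoexcited trivalent iridium complex oxidises to a 3π-electron enaminyl radical cation; this electrophilic radical adds to the terminal carbon of the vinyl group of 12, the benzylic radical takes a hydrogen atom from the thiol, iminium hydrolysis releases 14, and divalent iridium reduces the thiyl radical to close both cycles. The closest known reaction type is the triple-catalytic (photoredox, enamine, thiol hydrogen-atom transfer) enantioselective anti-Markovnikov α-alkylation of aldehydes with styrenes and other simple olefins. No ring is closed. The new stereocentre is set by the catalyst: in the (2R,5R)-imidazolidinone the enamine double bond lies away from the tert-butyl group and the benzyl group shields its Si face, so the olefin should be met on the Re face of C2, which for the priority order CHO > CH2CH2Ar > CH3 gives S. The step needs regioselectivity (terminal attack, secured by the benzene ring that stabilises the benzylic radical), chemoselectivity for the conjugated vinyl group over the isolated trisubstituted olefin (secured by conjugation and low steric demand) and configurational stability of the product (secured because the α-branched aldehyde 14 should re-form an enamine with the hindered amine only slowly at −40 °C).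

**Step 10**
Reactants: 14 2-(trimethylsilyl)ethyl 4-[(tert-butyldimethylsilyl)oxy]-3-[(2E)-4-[(tert-butyldimethylsilyl)oxy]-3-methylbut-2-en-1-yl]-5-[(3S)-3-methyl-4-oxobutyl]benzoate; 15 2-methyl-2-[(trimethylsilyl)oxy]but-3-yne
Product: 18 2-(trimethylsilyl)ethyl 4-[(tert-butyldimethylsilyl)oxy]-3-[(2E)-4-[(tert-butyldimethylsilyl)oxy]-3-methylbut-2-en-1-yl]-5-[(3S,5E)-4-hydroxy-3,7-dimethyl-7-[(trimethylsilyl)oxy]oct-5-en-1-yl]benzoate (both epimers at the carbinol carbon), via alkenylzirconocene chloride 16 (not isolated), via alkenyl(methyl)zinc 17 (not isolated)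
Conditions: 15, Cp2Zr(H)Cl, CH2Cl2, rt; Me2Zn, −65 °C; then 14, 0 °C; aq. NH4Cl
Reagents that add atoms: none
Why: syn-hydrozirconation places zirconium on the terminal carbon (E-alkenyl), zirconium-to-zinc transmetalation gives a weakly basic alkenylzinc whose 1,2-addition to the aldehyde should spare the ester and the α-stereocentre; the new carbinol centre is formed unselectively on purpose because step 11 removes it.

**Step 11**
Reactants: 18 2-(trimethylsilyl)ethyl 4-[(tert-butyldimethylsilyl)oxy]-3-[(2E)-4-[(tert-butyldimethylsilyl)oxy]-3-methylbut-2-en-1-yl]-5-[(3S,5E)-4-hydroxy-3,7-dimethyl-7-[(trimethylsilyl)oxy]oct-5-en-1-yl]benzoate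
Product: 19 2-(trimethylsilyl)ethyl 4-[(tert-butyldimethylsilyl)oxy]-3-[(2E)-4-[(tert-butyldimethylsilyl)oxy]-3-methylbut-2-en-1-yl]-5-[(3S,5E)-3,7-dimethyl-4-oxo-7-[(trimethylsilyl)oxy]oct-5-en-1-yl]benzoate
Conditions: Dess–Martin periodinane, NaHCO3, CH2Cl2, 0 °C to rt
Reagents that add atoms: none
Why: Dess–Martin oxidation of the secondary allylic alcohol under buffered, non-basic conditions should give the E-enone without epimerising the adjacent stereocentre and without touching the silyl groups.

**Step 12**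
Reactants: 19 2-(trimethylsilyl)ethyl 4-[(tert-butyldimethylsilyl)oxy]-3-[(2E)-4-[(tert-butyldimethylsilyl)oxy]-3-methylbut-2-en-1-yl]-5-[(3S,5E)-3,7-dimethyl-4-oxo-7-[(trimethylsilyl)oxy]oct-5-en-1-yl]benzoate
Product: 20 4-hydroxy-3-[(2E)-4-hydroxy-3-methylbut-2-en-1-yl]-5-[(3S,5E)-7-hydroxy-3,7-dimethyl-4-oxooct-5-en-1-yl]benzoic acid (CNP0120226.2)
Conditions: TBAF (6 equiv), THF, 0 °C to rt; aq. NH4Cl
Reagents that add atoms: none
Why: fluoride-induced global desilylation cleaves the three silyl ethers at silicon and fragments the 2-(trimethylsilyl)ethyl ester (β-elimination to carboxylate, ethylene and Me3SiF); short exposure at low temperature and a mildly acidic quench should protect the base-sensitive α-stereocentre.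

**Compound list**
1 | 3-bromo-4-hydroxybenzoic acid | OC(=O)c1ccc(O)c(Br)c1 | starting material
2 | 2-(trimethylsilyl)ethyl 3-bromo-4-hydroxybenzoate | C[Si](C)(C)CCOC(=O)c1ccc(O)c(Br)c1 | intermediate
3 | allyl bromide | C=CCBr | starting material
4 | 2-(trimethylsilyl)ethyl 4-(allyloxy)-3-bromobenzoate | C[Si](C)(C)CCOC(=O)c1ccc(OCC=C)c(Br)c1 | intermediate
5 | 2-(trimethylsilyl)ethyl 3-allyl-5-bromo-4-hydroxybenzoate | C[Si](C)(C)CCOC(=O)c1cc(Br)c(O)c(CC=C)c1 | intermediate
6 | 2-(trimethylsilyl)ethyl 3-allyl-5-bromo-4-[(tert-butyldimethylsilyl)oxy]benzoate | C[Si](C)(C)CCOC(=O)c1cc(Br)c(O[Si](C)(C)C(C)(C)C)c(CC=C)c1 | intermediate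
7 | methacrolein | C=C(C)C=O | starting material
8 | 2-(trimethylsilyl)ethyl 3-bromo-4-[(tert-butyldimethylsilyl)oxy]-5-[(2E)-3-methyl-4-oxobut-2-en-1-yl]benzoate | C[Si](C)(C)CCOC(=O)c1cc(Br)c(O[Si](C)(C)C(C)(C)C)c(C/C=C(\C)C=O)c1 | intermediate
9 | 2-(trimethylsilyl)ethyl 3-bromo-4-[(tert-butyldimethylsilyl)oxy]-5-[(2E)-4-hydroxy-3-methylbut-2-en-1-yl]benzoate | C[Si](C)(C)CCOC(=O)c1cc(Br)c(O[Si](C)(C)C(C)(C)C)c(C/C=C(\C)CO)c1 | intermediate
10 | 2-(trimethylsilyl)ethyl 3-bromo-4-[(tert-butyldimethylsilyl)oxy]-5-[(2E)-4-[(tert-butyldimethylsilyl)oxy]-3-methylbut-2-en-1-yl]benzoate | C[Si](C)(C)CCOC(=O)c1cc(Br)c(O[Si](C)(C)C(C)(C)C)c(C/C=C(\C)CO[Si](C)(C)C(C)(C)C)c1 | intermediate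
11 | tributyl(vinyl)stannane | C=C[Sn](CCCC)(CCCC)CCCC | starting material
12 | 2-(trimethylsilyl)ethyl 4-[(tert-butyldimethylsilyl)oxy]-3-[(2E)-4-[(tert-butyldimethylsilyl)oxy]-3-methylbut-2-en-1-yl]-5-vinylbenzoate | C[Si](C)(C)CCOC(=O)c1cc(C=C)c(O[Si](C)(C)C(C)(C)C)c(C/C=C(\C)CO[Si](C)(C)C(C)(C)C)c1 | intermediate
13 | propanal | CCC=O | starting material
14 | 2-(trimethylsilyl)ethyl 4-[(tert-butyldimethylsilyl)oxy]-3-[(2E)-4-[(tert-butyldimethylsilyl)oxy]-3-methylbut-2-en-1-yl]-5-[(3S)-3-methyl-4-oxobutyl]benzoate | C[Si](C)(C)CCOC(=O)c1cc(CC[C@H](C)C=O)c(O[Si](C)(C)C(C)(C)C)c(C/C=C(\C)CO[Si](C)(C)C(C)(C)C)c1 | intermediate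
15 | 2-methyl-2-[(trimethylsilyl)oxy]but-3-yne | C#CC(C)(C)O[Si](C)(C)C | starting material
16 | Cp2Zr(Cl)[(E)-CH=CH–C(CH3)2OSiMe3], alkenylzirconocene chloride (tetravalent zirconium), not isolated | C[Si](C)(C)OC(C)(C)/C=C/[Zr](Cl)(C1C=CC=C1)C1C=CC=C1 | intermediate
17 | CH3Zn[(E)-CH=CH–C(CH3)2OSiMe3], alkenyl(methyl)zinc, not isolated | C[Zn]/C=C/C(C)(C)O[Si](C)(C)C | intermediate
18 | 2-(trimethylsilyl)ethyl 4-[(tert-butyldimethylsilyl)oxy]-3-[(2E)-4-[(tert-butyldimethylsilyl)oxy]-3-methylbut-2-en-1-yl]-5-[(3S,5E)-4-hydroxy-3,7-dimethyl-7-[(trimethylsilyl)oxy]oct-5-en-1-yl]benzoate (carbinol epimers) | C[Si](C)(C)CCOC(=O)c1cc(CC[C@H](C)C(O)/C=C/C(C)(C)O[Si](C)(C)C)c(O[Si](C)(C)C(C)(C)C)c(C/C=C(\C)CO[Si](C)(C)C(C)(C)C)c1 | intermediate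
19 | 2-(trimethylsilyl)ethyl 4-[(tert-butyldimethylsilyl)oxy]-3-[(2E)-4-[(tert-butyldimethylsilyl)oxy]-3-methylbut-2-en-1-yl]-5-[(3S,5E)-3,7-dimethyl-4-oxo-7-[(trimethylsilyl)oxy]oct-5-en-1-yl]benzoate | C[Si](C)(C)CCOC(=O)c1cc(CC[C@H](C)C(=O)/C=C/C(C)(C)O[Si](C)(C)C)c(O[Si](C)(C)C(C)(C)C)c(C/C=C(\C)CO[Si](C)(C)C(C)(C)C)c1 | intermediate
20 | 4-hydroxy-3-[(2E)-4-hydroxy-3-methylbut-2-en-1-yl]-5-[(3S,5E)-7-hydroxy-3,7-dimethyl-4-oxooct-5-en-1-yl]benzoic acid | C/C(=C\Cc1cc(C(=O)O)cc(CC[C@H](C)C(=O)/C=C/C(C)(C)O)c1O)CO | target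

**Step count and risks**
Total step count: 12. Longest linear sequence: 12 steps (1 to 20); the other starting materials 3, 7, 11, 13 and 15 are bought.

Steps most likely to fail:

1. Step 9 (key step). Radical addition to the ortho-silyloxy vinylarene may be slower than self-aldolisation of propanal, the thiol may be consumed by thiol–ene addition, and facial selectivity may be poor or eroded by re-enamination of the product. The fallback sets out from 12 and comes back at 14, with a covalently bound auxiliary instead of a catalyst setting the centre. Chemoselective hydroboration of the vinyl group (9-BBN, THF, then NaBO3·4H2O) should give the 2-hydroxyethyl arene F1, and Appel iodination (I2, PPh3, imidazole, CH2Cl2) the 2-iodoethyl arene F2. Propanal 13 and SAMP, (S)-1-amino-2-(methoxymethyl)pyrrolidine, give propanal SAMP-hydrazone F3. Its azaenolate (LiN(i-Pr)2, THF, 0 °C) would be alkylated with F2 at −100 °C to the alkylated hydrazone F4, for which the established sense of the auxiliary should give S. Cleavage with saturated aqueous oxalic acid/Et2O would return aldehyde 14.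

2. Step 12. Fluoride or the liberated phenoxide may epimerise the α-stereocentre of the ketone, and cleavage of the 2-(trimethylsilyl)ethyl ester may be incomplete at the low temperature this sensitivity demands. The fallback sets out from 18 and comes back at 20, so that fluoride acts before any ketone exists. TBAF in THF on 18 should give the fully desilylated hydroxy acid F5. MnO2 (acetone, rt) would oxidise both allylic alcohols to the keto-enal F6. Chemoselective reduction of the aldehyde in the presence of the enone (NaBH4, EtOH/CH2Cl2, −78 °C) would then give 20.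

3. Step 5. Ruthenium hydride species may isomerise the allyl arene into conjugation, and the electron-poor, 1,1-disubstituted partner may give slow turnover and incomplete conversion. The fallback sets out from 6 and comes back at 8, replacing metathesis by olefination. Lemieux–Johnson cleavage of the allyl group (OsO4 cat., NaIO4, 2,6-lutidine, dioxane/H2O) should give the arylacetaldehyde F7. Wittig reaction with the stabilised ylide Ph3P=C(CH3)CHO (toluene, 80 °C) would give the E-enal 8.

**Further compounds**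
F1 | step 9 | 2-(trimethylsilyl)ethyl 4-[(tert-butyldimethylsilyl)oxy]-3-[(2E)-4-[(tert-butyldimethylsilyl)oxy]-3-methylbut-2-en-1-yl]-5-(2-hydroxyethyl)benzoate | C[Si](C)(C)CCOC(=O)c1cc(CCO)c(O[Si](C)(C)C(C)(C)C)c(C/C=C(\C)CO[Si](C)(C)C(C)(C)C)c1
F2 | step 9 | 2-(trimethylsilyl)ethyl 4-[(tert-butyldimethylsilyl)oxy]-3-[(2E)-4-[(tert-butyldimethylsilyl)oxy]-3-methylbut-2-en-1-yl]-5-(2-iodoethyl)benzoate | C[Si](C)(C)CCOC(=O)c1cc(CCI)c(O[Si](C)(C)C(C)(C)C)c(C/C=C(\C)CO[Si](C)(C)C(C)(C)C)c1
F3 | step 9 | propanal SAMP-hydrazone, (S,E)-N-[2-(methoxymethyl)pyrrolidin-1-yl]propan-1-imine | CC/C=N/N1CCC[C@H]1COC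
F4 | step 9 | SAMP-hydrazone of aldehyde 14, (S) at the new α-carbon | C[Si](C)(C)CCOC(=O)c1cc(CC[C@H](C)/C=N/N2CCC[C@H]2COC)c(O[Si](C)(C)C(C)(C)C)c(C/C=C(\C)CO[Si](C)(C)C(C)(C)C)c1
F5 | step 12 | 4-hydroxy-3-[(2E)-4-hydroxy-3-methylbut-2-en-1-yl]-5-[(3S,5E)-4,7-dihydroxy-3,7-dimethyloct-5-en-1-yl]benzoic acid (carbinol epimers) | CC(C)(O)/C=C/C(O)[C@@H](C)CCc1cc(C(=O)O)cc(C/C=C(\C)CO)c1O
F6 | step 12 | 4-hydroxy-3-[(2E)-3-methyl-4-oxobut-2-en-1-yl]-5-[(3S,5E)-7-hydroxy-3,7-dimethyl-4-oxooct-5-en-1-yl]benzoic acid | CC(C)(O)/C=C/C(=O)[C@@H](C)CCc1cc(C(=O)O)cc(C/C=C(\C)C=O)c1O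
F7 | step 5 | 2-(trimethylsilyl)ethyl 3-bromo-4-[(tert-butyldimethylsilyl)oxy]-5-(2-oxoethyl)benzoate | C[Si](C)(C)CCOC(=O)c1cc(Br)c(O[Si](C)(C)C(C)(C)C)c(CC=O)c1
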